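**Abbreviations:** TES = triethylsilyl, TIPS = triisopropylsilyl, TBS = tert-butyldimethylsilyl, MOM = methoxymethyl, THP = tetrahydropyran-2-yl.

## Analysis of the target

The target is a flavanone: a 2,3-dihydrochromen-4-one (ring C: O1, C2, C3, C4; fused to ring A through C4a and C8a) carrying a 2,4-dihydroxyphenyl ring B at C2. Ring A has only one free position (C6): C5 bears a methoxy group, C7 a free hydroxyl and C8 a saturated CH2 that leads into a 2-isopropenyl-5-hydroxy-5-methylhexyl chain. There are two stereocentres, C2 (S) in ring C and the chain methine (R). They are too far apart to influence each other, so each must be set by its own reagent control. C2 is fragile: base opens ring C by E1cB elimination to the open-chain enone, and acid can ionise the C2–O1 bond, which is benzylic to a doubly oxygenated arene. The isopropenyl group rules out hydrogenolysis, acid would add the C7 hydroxyl across it or ionise the tertiary alcohol, and the C5 methyl ether rules out Lewis-acid dealkylation at the end. The difficulties are therefore to create C2 late under neutral conditions, to differentiate three ring A oxygens, and to attach a branched alkyl chain at C8 between two of them. The plan rests on one feature: C4 is an aryl ketone carbon on C4a and lies three atoms from O1 (C4–C3–C2–O1). Ring C can therefore be read as the adduct of a C4 aldehyde C–H across the double bond of an O1-bound 1-arylvinyl group, whose internal carbon becomes C2.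

## Retrosynthetic reasoning

**31 ⇒ 30.** The three phenols and the tertiary alcohol of 31 are unmasked last. All four are carried as silyl ethers because buffered fluoride touches neither C2, the isopropenyl group nor the methyl ether. No skeletal bond is cut.

**30 ⇒ 29.** Ring C is opened at C3–C4. This leads back to aldehyde 29, in which C4 is a formyl group on C4a and C2/C3 are the two carbons of a 1-arylvinyl ether on O1. The forward reaction is an intramolecular, enantioselective alkene hydroacylation. It forms the last skeletal bond, closes ring C and creates C2 as a C–H bond with no acid or base, so the new centre cannot racemise through ring opening. Cutting O1–C2 or C4–C4a instead would require C2 to be made earlier and carried through ionising or basic steps.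

**29 ⇒ 27.** The formyl carbon is cut from C4a and traced back to a bromine atom. Deprotonation at this stage would not be site-defined, because both remaining ring A hydrogens (C4a–H and C6–H) lie between two ether oxygens. It would also expose four silyl ethers and a styrene-type double bond to a strong base. Bromine–lithium exchange on 27 (through 28) is site-specific and fast at −78 °C.

**27 ⇒ 26 ⇒ 22 + 25.** The C3 methylene of the enol ether is removed to give the ester carbonyl of 26; the forward step is a titanium-mediated carbonyl methylenation, for which aryl benzoates are established substrates. Ester 26 is cut at O1–C2 into phenol 22 and acid chloride 25. Compound 25 comes from silyl ester 24 and this from acid 23, so ring B enters with both phenols already protected.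

**22 ⇒ 21 ⇒ 19 ⇒ 17.** The bromine is introduced while ring A is still symmetric (17 → 19), where the two ring hydrogens are equivalent and only one bromide can form. The bromine then also distinguishes the two oxygens: after removal of both acetals (19 → 21) the hydroxyl next to bromine is the more hindered, so a bulky silyl group should go to the other one (21 → 22). This fixes which oxygen becomes O7 and which O1.

**17 ⇒ 15 + 16.** The C8–CH2 bond is cut between an aryl iodide and a primary alkylzinc reagent (Negishi coupling). The bond lies between two ortho oxygens, where alkylation of an aryl anion with a β-branched halide would be slow; a palladium-catalysed coupling with a functional-group-tolerant zinc reagent is the dependable choice. The chain stereocentre is β to zinc and is not touched.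

**15 ⇒ 13 ⇒ 12.** The iodine is placed between the two acetal oxygens of 13 by directed metalation; 13 is the bis-acetal of 12.

**16 ⇒ 11 ⇒ 10 ⇒ 9 ⇒ 8 ⇒ 7 ⇒ 4 + 5, and 4 ⇒ 1 + 2.** The chain is a lavandulyl unit whose prenyl double bond is hydrated. Its stereocentre comes from a deconjugative auxiliary-controlled alkylation of imide 4 with 5. This step creates the isopropenyl group and the stereocentre together. The tertiary alcohol follows from selective epoxidation of the more electron-rich prenyl alkene (7 → 8) and hydride opening, which is merged with reductive removal of the auxiliary (8 → 9). Imide 4 is made from 1 and 2.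

## Alternatives that were turned down

**Alternative 1: ring A by benzannulation.**
- Disconnection: ring A itself is taken apart. The phenol A1 would arise from 3-methoxycyclobut-2-enone A2 and the ynol silyl ether A3, which would be made from (R)-limonene A4 by cleavage of the ring double bond.
- Forward key step: heating A2 with A3. Electrocyclic opening of A2 to a vinylketene, [2+2] addition to A3, a second ring opening and a six-electron closure give A1. The two alkyne carbons become C7 and C8; the four carbons of A2 become C8a, C4a, C5 and C6.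
- For: the three ring A oxygens emerge differentiated in one step, and the chain stereocentre comes from the chiral pool without an auxiliary or cross-coupling. On oxygen differentiation it is stronger than the chosen route, which needs steps 11 and 12.
- Against: it is only a ring A synthesis. A1 is the debromo analogue of phenol 22 and still needs a ring C construction and control of C2. A1 has no handle at C4a, so the formyl group would have to come from a lithiation that must choose between two similar positions. A3 is heat- and acid-sensitive and lies several steps from A4, including a selective cleavage next to the isopropenyl group.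
- Comparison: step count is not lower. The chosen route places a bromine at C4a while the ring is symmetric, and its single risky step solves ring C and C2 together.

**Alternative 2: fluoroarene, substitution at C8a.**
- Disconnection: O1–C8a.
- Forward key step: the C2 alkoxide of the β-hydroxy ketone A6, formed with a carbonate base in a polar aprotic solvent, displaces fluoride ortho to the ketone and gives the tris(allyl) ether A5 (6-exo closure).
- For: C2 is set earlier by a well-precedented asymmetric aldol or reduction and is retained, because the C2–O bond is never broken. The ring closure is not a new reaction type. On precedent this alternative is stronger than the chosen one.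
- Against: ring A of A6 needs five different substituents including fluorine, which means a longer ring A synthesis. The two alkoxy groups donate into the ketone and weaken its activation, so the substitution needs heat and base. Under those conditions A6 can undergo retro-aldol cleavage or E1cB dehydration, and A5 can ring-open, which erodes C2. The allyl ethers need a separate removal with zerovalent palladium and cannot be present in a rhodium hydride step.
- Comparison: the chosen route trades precedent for neutrality. C2 is formed as a C–H bond in the last bond-forming step and is never exposed to base.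

**Alternative 3: Mitsunobu ether, then Friedel–Crafts closure.**
- Disconnection: O1–C2 (Mitsunobu etherification with inversion), then C4–C4a.
- Forward key step: the acid A8, activated in situ as a mixed perfluoroacyl anhydride, acylates C4a intramolecularly and gives the triacetate A7.
- For: both steps are classical. The tether can reach only C4a, so the acylation is regiospecific and ring A needs no bromine or formyl handle. On this point it is stronger than the chosen route.
- Against: the Mitsunobu step must displace at a secondary benzylic carbinol that carries ortho and para oxygen donors, with a 2,6-disubstituted phenol as nucleophile; ionisation would cause racemisation and elimination to the cinnamate. The acylation liberates a strong acid that can ionise the same benzylic C2–O1 bond in A8 and A7, and that threatens the isopropenyl group and the tertiary silyl ether. The acetates reduce the nucleophilicity of ring A, and their removal needs basic conditions under which flavanones ring-open.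
- Comparison: step count is similar. The chosen route avoids both acid and base once C2 exists.

Key step: step 17

## Route

**Assumptions**
- The sense of induction of the rhodium–bisphosphine catalyst in step 17 cannot be derived from precedent for this substrate class. Whichever enantiomer of DTBM-SEGPHOS delivers the 2S product is to be used.
- Compound 8 is carried as both epimers at the oxirane carbon, since that centre becomes CH2 in step 4.

Step 1
Reactants: 1 (S)-4-benzyl-2-oxazolidinone; 2 3-methylbut-2-enoyl chloride
Product: 4 (4S)-4-benzyl-3-(3-methylbut-2-enoyl)oxazolidin-2-one, via N-lithio oxazolidinone 3 (not isolated)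
Conditions: n-BuLi, THF, −78 °C; then 2, −78 → 0 °C
Reagents that add atoms: none
Why: N-acylation of the lithiated auxiliary by the acid chloride is the standard way to an Evans imide; the auxiliary centre is not involved.

Step 2
Reactants: 4 (4S)-4-benzyl-3-(3-methylbut-2-enoyl)oxazolidin-2-one; 5 prenyl bromide
Product: 7 (4S)-4-benzyl-3-[(2S)-5-methyl-2-(prop-1-en-2-yl)hex-4-enoyl]oxazolidin-2-one, via sodium dienolate 6 (not isolated)
Conditions: NaN(SiMe3)2, THF, −78 °C; then 5, −78 → −40 °C
Reagents that add atoms: none
Why: Evans alkylation in its deconjugative form: γ-deprotonation of the s-cis enoyl imide gives the chelated Z-dienolate, which reacts at its α-carbon on the face opposite the benzyl group; this creates the isopropenyl group and sets the chain stereocentre (descriptor S here, R in the target after the change of substituent priorities).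

Step 3
Reactants: 7 (4S)-4-benzyl-3-[(2S)-5-methyl-2-(prop-1-en-2-yl)hex-4-enoyl]oxazolidin-2-one
Product: 8 (4S)-4-benzyl-3-[(2S)-2-[(3,3-dimethyloxiran-2-yl)methyl]-3-methylbut-3-enoyl]oxazolidin-2-one (both epimers at the oxirane carbon)
Conditions: mCPBA (1.05 equiv), NaHCO3, CH2Cl2, −10 → 0 °C
Reagents that add atoms: 3-chloroperoxybenzoic acid, O=C(OO)c1cccc(Cl)c1
Why: Prilezhaev epoxidation; the trisubstituted prenyl alkene is much more nucleophilic than the 1,1-disubstituted alkene that is allylic to the imide carbonyl, so one equivalent of peracid should react only at the prenyl group.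

Step 4
Reactants: 8 (4S)-4-benzyl-3-[(2S)-2-[(3,3-dimethyloxiran-2-yl)methyl]-3-methylbut-3-enoyl]oxazolidin-2-one
Product: 9 (2S)-5-methyl-2-(prop-1-en-2-yl)hexane-1,5-diol
Conditions: LiAlH4, THF, 0 → 45 °C; then H2O, aq. NaOH
Reagents that add atoms: none
Why: Hydride reduction cleaves the imide to the primary alcohol with release of the auxiliary and opens the epoxide by SN2 attack at its secondary carbon, which gives the tertiary alcohol (net Markovnikov hydration of the prenyl group); the acyl group is reduced at 0 °C before heating, so the α-centre is not enolised.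

Step 5
Reactants: 9 (2S)-5-methyl-2-(prop-1-en-2-yl)hexane-1,5-diol
Product: 10 (5S)-6-iodo-2-methyl-5-(prop-1-en-2-yl)hexan-2-ol
Conditions: I2, PPh3, imidazole, CH2Cl2, 0 °C
Reagents that add atoms: iodine, II
Why: Appel iodination; the alkoxyphosphonium ion forms at the primary hydroxyl and is displaced by iodide, while the tertiary alcohol is too hindered to react at 0 °C.

Step 6
Reactants: 10 (5S)-6-iodo-2-methyl-5-(prop-1-en-2-yl)hexan-2-ol
Product: 11 triethyl{[(5S)-6-iodo-2-methyl-5-(prop-1-en-2-yl)hexan-2-yl]oxy}silane
Conditions: Et3SiOTf, 2,6-lutidine, CH2Cl2, −78 → 0 °C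
Reagents that add atoms: triethylsilyl trifluoromethanesulfonate, CC[Si](CC)(CC)OS(=O)(=O)C(F)(F)F
Why: Silylation of a tertiary alcohol with a silyl triflate; the TES ether protects the hydroxyl through the organozinc, organolithium and titanium steps and is still fluoride-labile at the end.

Step 7
Reactants: 12 5-methoxyresorcinol
Product: 13 1-methoxy-3,5-bis(methoxymethoxy)benzene
Conditions: MOMCl, i-Pr2NEt, CH2Cl2, 0 °C → rt
Reagents that add atoms: chloromethyl methyl ether, COCCl
Why: O-alkylation of both phenols; the MOM ethers serve as directing groups for the two metalations (steps 8 and 10).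

Step 8
Reactants: 13 1-methoxy-3,5-bis(methoxymethoxy)benzene
Product: 15 2-iodo-5-methoxy-1,3-bis(methoxymethoxy)benzene, via aryllithium 14 (not isolated)
Conditions: n-BuLi, THF, 0 °C; then I2, −78 °C → rt
Reagents that add atoms: iodine, II
Why: Directed ortho-metalation; the position between the two chelating MOM ethers is the most acidic and should be lithiated in preference to those next to the methoxy group, and iodine traps the aryllithium.

Step 9
Reactants: 11 triethyl{[(5S)-6-iodo-2-methyl-5-(prop-1-en-2-yl)hexan-2-yl]oxy}silane; 15 2-iodo-5-methoxy-1,3-bis(methoxymethoxy)benzene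
Product: 17 triethyl{[(5R)-6-[4-methoxy-2,6-bis(methoxymethoxy)phenyl]-2-methyl-5-(prop-1-en-2-yl)hexan-2-yl]oxy}silane, via alkylzinc iodide 16 (not isolated)
Conditions: Zn dust (activated with BrCH2CH2Br and Me3SiCl), LiCl, THF, 40 °C; then 15, Pd(OAc)2 (3 mol %), SPhos (6 mol %), THF, 25 → 50 °C
Reagents that add atoms: none
Why: Negishi coupling; zinc inserts into the primary C–I bond, and the bulky biarylphosphine lets palladium couple the doubly ortho-substituted aryl iodide with a primary alkylzinc; the stereocentre is β to zinc and untouched (the descriptor changes from S to R only because CH2–aryl ranks below isopropenyl).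

Step 10
Reactants: 17 triethyl{[(5R)-6-[4-methoxy-2,6-bis(methoxymethoxy)phenyl]-2-methyl-5-(prop-1-en-2-yl)hexan-2-yl]oxy}silane
Product: 19 {[(5R)-6-[3-bromo-4-methoxy-2,6-bis(methoxymethoxy)phenyl]-2-methyl-5-(prop-1-en-2-yl)hexan-2-yl]oxy}triethylsilane, via aryllithium 18 (not isolated)
Conditions: n-BuLi, THF, 0 °C; then BrCCl2CCl2Br, −78 °C → rt
Reagents that add atoms: 1,2-dibromo-1,1,2,2-tetrachloroethane, ClC(Cl)(Br)C(Cl)(Cl)Br
Why: Directed ortho-metalation; the two ring hydrogens of 17 are equivalent, each between a MOM ether and the methoxy group, so only one aryllithium can form, and the bromine donor converts it into the bromide that later becomes the formyl group.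

Step 11
Reactants: 19 {[(5R)-6-[3-bromo-4-methoxy-2,6-bis(methoxymethoxy)phenyl]-2-methyl-5-(prop-1-en-2-yl)hexan-2-yl]oxy}triethylsilane
Product: 21 4-bromo-5-methoxy-2-[(2R)-5-methyl-2-(prop-1-en-2-yl)-5-(TESO)hexyl]benzene-1,3-diol, via bis(trimethylsilyl) ether 20 (not isolated)
Conditions: Me3SiOTf (4 equiv), 2,2′-bipyridyl (6 equiv), CH2Cl2, 0 °C → rt; then H2O
Reagents that add atoms: none
Why: Acetal cleavage without Brønsted acid; the silyl triflate–bipyridyl pair converts aryl MOM ethers into aryl trimethylsilyl ethers, which hydrolyse on aqueous work-up, so the isopropenyl group and the tertiary TES ether should survive.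

Step 12
Reactants: 21 4-bromo-5-methoxy-2-[(2R)-5-methyl-2-(prop-1-en-2-yl)-5-(TESO)hexyl]benzene-1,3-diol
Product: 22 2-bromo-3-methoxy-6-[(2R)-5-methyl-2-(prop-1-en-2-yl)-5-(TESO)hexyl]-5-(TIPSO)phenol
Conditions: i-Pr3SiCl (1.1 equiv), imidazole, DMF, 0 °C → rt
Reagents that add atoms: chlorotriisopropylsilane, CC(C)[Si](Cl)(C(C)C)C(C)C
Why: Site-selective silylation; the bulky silyl chloride should react at the hydroxyl flanked by CH2 and H and not at the one wedged between CH2 and bromine, which fixes the future O7 as the TIPS ether and leaves the future O1 free.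

Step 13
Reactants: 23 2,4-dihydroxybenzoic acid
Product: 24 tert-butyldimethylsilyl 2,4-bis(tert-butyldimethylsilyloxy)benzoate
Conditions: t-BuMe2SiCl (3.6 equiv), imidazole, DMF, rt
Reagents that add atoms: tert-butylchlorodimethylsilane, CC(C)(C)[Si](C)(C)Cl
Why: Exhaustive silylation of the two phenols and the carboxylic acid gives a silyl ester that can be turned into the acid chloride without free acid.

Step 14
Reactants: 24 tert-butyldimethylsilyl 2,4-bis(tert-butyldimethylsilyloxy)benzoate; 22 2-bromo-3-methoxy-6-[(2R)-5-methyl-2-(prop-1-en-2-yl)-5-(TESO)hexyl]-5-(TIPSO)phenol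
Product: 26 2-bromo-3-methoxy-6-[(2R)-5-methyl-2-(prop-1-en-2-yl)-5-(TESO)hexyl]-5-(TIPSO)phenyl 2,4-bis(tert-butyldimethylsilyloxy)benzoate, via acid chloride 25 (not isolated)
Conditions: (COCl)2, DMF (cat.), CH2Cl2, 0 °C → rt, concentrate; then 22, Et3N, DMAP, CH2Cl2, 0 °C → rt
Reagents that add atoms: none
Why: The silyl ester is converted directly into the acid chloride by Vilsmeier-type activation without hydrogen chloride, so the aryl silyl ethers are kept; DMAP-catalysed acylation then esterifies the hindered but acidic phenol.

Step 15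
Reactants: 26 2-bromo-3-methoxy-6-[(2R)-5-methyl-2-(prop-1-en-2-yl)-5-(TESO)hexyl]-5-(TIPSO)phenyl 2,4-bis(tert-butyldimethylsilyloxy)benzoate
Product: 27 2-bromo-3-methoxy-6-[(2R)-5-methyl-2-(prop-1-en-2-yl)-5-(TESO)hexyl]-5-(TIPSO)phenyl 1-[2,4-bis(tert-butyldimethylsilyloxy)phenyl]vinyl ether
Conditions: Cp2TiMe2 (3 equiv), toluene, 70 °C, dark; filtration through basic alumina
Reagents that add atoms: dimethyltitanocene, [CH3-].[CH3-].[Ti+4].c1cc[cH-]c1.c1cc[cH-]c1
Why: Petasis methylenation; the thermally generated titanium methylidene adds [2+2] to the ester carbonyl and cycloreverts to the enol ether, a conversion established for aryl benzoates; aryl bromide and silyl ethers are inert, and methylene exchange with the isopropenyl group is degenerate.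

Step 16
Reactants: 27 2-bromo-3-methoxy-6-[(2R)-5-methyl-2-(prop-1-en-2-yl)-5-(TESO)hexyl]-5-(TIPSO)phenyl 1-[2,4-bis(tert-butyldimethylsilyloxy)phenyl]vinyl ether
Product: 29 2-({1-[2,4-bis(tert-butyldimethylsilyloxy)phenyl]vinyl}oxy)-6-methoxy-3-[(2R)-5-methyl-2-(prop-1-en-2-yl)-5-(TESO)hexyl]-4-(TIPSO)benzaldehyde, via aryllithium 28 (not isolated)
Conditions: n-BuLi (1.1 equiv), THF, −78 °C; then DMF, −78 → 0 °C; pH 7 phosphate buffer
Reagents that add atoms: N,N-dimethylformamide, CN(C)C=O
Why: Bromine–lithium exchange at −78 °C is faster than any deprotonation or addition elsewhere in 27 and gives an aryllithium stabilised by two ortho oxygens; formylation with the formamide (Bouveault reaction) and buffered work-up spare the acid-labile enol ether.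

Step 17
Reactants: 29 2-({1-[2,4-bis(tert-butyldimethylsilyloxy)phenyl]vinyl}oxy)-6-methoxy-3-[(2R)-5-methyl-2-(prop-1-en-2-yl)-5-(TESO)hexyl]-4-(TIPSO)benzaldehyde
Product: 30 (2S)-2-[2,4-bis(tert-butyldimethylsilyloxy)phenyl]-5-methoxy-8-[(2R)-5-methyl-2-(prop-1-en-2-yl)-5-(TESO)hexyl]-7-(TIPSO)-2,3-dihydro-4H-chromen-4-one
Conditions: [Rh(cod)2]BF4 (5 mol %), DTBM-SEGPHOS (5.5 mol %, enantiomer chosen for the 2S product), activated with H2 then purged with Ar, ClCH2CH2Cl, 60 °C
Reagents that add atoms: none
Why: Proposed new method: the cationic bisphosphine complex of monovalent rhodium, freed of cyclooctadiene, should add oxidatively into the aldehyde C–H bond of 29 to give an acyl hydride of trivalent rhodium that is held by the two flanking ether oxygens (O1 and the C5 methoxy) and by the nearby enol ether double bond. Migratory insertion of that alkene into Rh–H is expected to put hydrogen on the aryl-bearing carbon (the future C2) and rhodium on the terminal CH2, because the opposite sense would need a tertiary alkylrhodium bearing aryl and aryloxy groups inside the pocket of the bulky ligand; the result is a seven-membered acyl(alkyl)rhodacycle. Reductive elimination then forms C3–C4 and closes ring C; both alkene carbons end up in the new six-membered ring, so the closure is formally 6-endo-trig. The closest known reaction type is the rhodium-catalysed enantioselective intramolecular hydroacylation of 1,1-disubstituted alkenes tethered to aryl aldehydes, which gives five- and six-membered ketones with a β-stereocentre; the new elements are an enol ether as the alkene and an oxygen atom in the tether. C2 is created as a C–H bond in the insertion step, and its configuration is decided by which face of the enol ether the chiral bisphosphine presents to the hydride (catalyst control; the chain centre is too remote to interfere). The step needs cyclisation to outrun decarbonylation, which the chelating ortho oxygens and the short tether should secure by keeping the acyl rhodium saturated and the alkene close. It also needs chemoselectivity over the isopropenyl group, which could only react through a large ring, and the enol ether has no allylic hydrogen, so the usual alkene isomerisation cannot occur. No acid or base is present, so the flavanone cannot ring-open and C2 cannot epimerise.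

Step 18
Reactants: 30 (2S)-2-[2,4-bis(tert-butyldimethylsilyloxy)phenyl]-5-methoxy-8-[(2R)-5-methyl-2-(prop-1-en-2-yl)-5-(TESO)hexyl]-7-(TIPSO)-2,3-dihydro-4H-chromen-4-one
Product: 31 (2S)-2-(2,4-dihydroxyphenyl)-7-hydroxy-8-[(2R)-5-hydroxy-5-methyl-2-(prop-1-en-2-yl)hexyl]-5-methoxy-2,3-dihydro-4H-chromen-4-one
Conditions: Bu4NF (6 equiv), AcOH (6 equiv), THF, 0 °C → rt
Reagents that add atoms: none
Why: Fluoride-induced desilylation of three aryl silyl ethers and the tertiary TES ether; acetic acid protonates the phenoxides as they form, so ring C should not open by E1cB elimination and C2 should keep its configuration.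

## Compound list

1 | (S)-4-benzyl-2-oxazolidinone | O=C1N[C@@H](Cc2ccccc2)CO1 | starting material
2 | 3-methylbut-2-enoyl chloride | CC(C)=CC(=O)Cl | starting material
3 | (S)-4-benzyl-3-lithio-2-oxazolidinone | [Li]N1[C@@H](Cc2ccccc2)COC1=O | intermediate
4 | (4S)-4-benzyl-3-(3-methylbut-2-enoyl)oxazolidin-2-one | CC(C)=CC(=O)N1[C@@H](Cc2ccccc2)COC1=O | intermediate
5 | prenyl bromide (1-bromo-3-methylbut-2-ene) | CC(C)=CCBr | starting material
6 | sodium Z-dienolate of 4 | C=C(C)/C=C(\[O-])N1[C@@H](Cc2ccccc2)COC1=O.[Na+] | intermediate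
7 | (4S)-4-benzyl-3-[(2S)-5-methyl-2-(prop-1-en-2-yl)hex-4-enoyl]oxazolidin-2-one | C=C(C)[C@H](CC=C(C)C)C(=O)N1[C@@H](Cc2ccccc2)COC1=O | intermediate
8 | (4S)-4-benzyl-3-[(2S)-2-[(3,3-dimethyloxiran-2-yl)methyl]-3-methylbut-3-enoyl]oxazolidin-2-one (both oxirane epimers) | C=C(C)[C@H](CC1OC1(C)C)C(=O)N1[C@@H](Cc2ccccc2)COC1=O | intermediate
9 | (2S)-5-methyl-2-(prop-1-en-2-yl)hexane-1,5-diol | C=C(C)[C@H](CCC(C)(C)O)CO | intermediate
10 | (5S)-6-iodo-2-methyl-5-(prop-1-en-2-yl)hexan-2-ol | C=C(C)[C@H](CCC(C)(C)O)CI | intermediate
11 | triethyl{[(5S)-6-iodo-2-methyl-5-(prop-1-en-2-yl)hexan-2-yl]oxy}silane | C=C(C)[C@H](CCC(C)(C)O[Si](CC)(CC)CC)CI | intermediate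
12 | 5-methoxyresorcinol | COc1cc(O)cc(O)c1 | starting material
13 | 1-methoxy-3,5-bis(methoxymethoxy)benzene | COCOc1cc(OC)cc(OCOC)c1 | intermediate
14 | [4-methoxy-2,6-bis(methoxymethoxy)phenyl]lithium | [Li]c1c(OCOC)cc(OC)cc1OCOC | intermediate
15 | 2-iodo-5-methoxy-1,3-bis(methoxymethoxy)benzene | COCOc1cc(OC)cc(OCOC)c1I | intermediate
16 | iodo[(2S)-5-methyl-2-(prop-1-en-2-yl)-5-(triethylsilyloxy)hexyl]zinc | C=C(C)[C@H](CCC(C)(C)O[Si](CC)(CC)CC)C[Zn]I | intermediate
17 | triethyl{[(5R)-6-[4-methoxy-2,6-bis(methoxymethoxy)phenyl]-2-methyl-5-(prop-1-en-2-yl)hexan-2-yl]oxy}silane | C=C(C)[C@H](CCC(C)(C)O[Si](CC)(CC)CC)Cc1c(OCOC)cc(OC)cc1OCOC | intermediate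
18 | 3-lithio derivative of 17 (lithium between a MOM ether and the methoxy group) | C=C(C)[C@H](CCC(C)(C)O[Si](CC)(CC)CC)Cc1c(OCOC)c([Li])c(OC)cc1OCOC | intermediate
19 | {[(5R)-6-[3-bromo-4-methoxy-2,6-bis(methoxymethoxy)phenyl]-2-methyl-5-(prop-1-en-2-yl)hexan-2-yl]oxy}triethylsilane | C=C(C)[C@H](CCC(C)(C)O[Si](CC)(CC)CC)Cc1c(OCOC)c(Br)c(OC)cc1OCOC | intermediate
20 | bis(trimethylsilyl) ether of 21 | C=C(C)[C@H](CCC(C)(C)O[Si](CC)(CC)CC)Cc1c(O[Si](C)(C)C)c(Br)c(OC)cc1O[Si](C)(C)C | intermediate
21 | 4-bromo-5-methoxy-2-[(2R)-5-methyl-2-(prop-1-en-2-yl)-5-(triethylsilyloxy)hexyl]benzene-1,3-diol | C=C(C)[C@H](CCC(C)(C)O[Si](CC)(CC)CC)Cc1c(O)c(Br)c(OC)cc1O | intermediate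
22 | 2-bromo-3-methoxy-6-[(2R)-5-methyl-2-(prop-1-en-2-yl)-5-(triethylsilyloxy)hexyl]-5-(triisopropylsilyloxy)phenol | C=C(C)[C@H](CCC(C)(C)O[Si](CC)(CC)CC)Cc1c(O)c(Br)c(OC)cc1O[Si](C(C)C)(C(C)C)C(C)C | intermediate
23 | 2,4-dihydroxybenzoic acid | O=C(O)c1ccc(O)cc1O | starting material
24 | tert-butyldimethylsilyl 2,4-bis(tert-butyldimethylsilyloxy)benzoate | CC(C)(C)[Si](C)(C)OC(=O)c1ccc(O[Si](C)(C)C(C)(C)C)cc1O[Si](C)(C)C(C)(C)C | intermediate
25 | 2,4-bis(tert-butyldimethylsilyloxy)benzoyl chloride | O=C(Cl)c1ccc(O[Si](C)(C)C(C)(C)C)cc1O[Si](C)(C)C(C)(C)C | intermediate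
26 | 2-bromo-3-methoxy-6-[(2R)-5-methyl-2-(prop-1-en-2-yl)-5-(triethylsilyloxy)hexyl]-5-(triisopropylsilyloxy)phenyl 2,4-bis(tert-butyldimethylsilyloxy)benzoate | C=C(C)[C@H](CCC(C)(C)O[Si](CC)(CC)CC)Cc1c(O[Si](C(C)C)(C(C)C)C(C)C)cc(OC)c(Br)c1OC(=O)c1ccc(O[Si](C)(C)C(C)(C)C)cc1O[Si](C)(C)C(C)(C)C | intermediate
27 | 2-bromo-3-methoxy-6-[(2R)-5-methyl-2-(prop-1-en-2-yl)-5-(triethylsilyloxy)hexyl]-5-(triisopropylsilyloxy)phenyl 1-[2,4-bis(tert-butyldimethylsilyloxy)phenyl]vinyl ether | C=C(C)[C@H](CCC(C)(C)O[Si](CC)(CC)CC)Cc1c(O[Si](C(C)C)(C(C)C)C(C)C)cc(OC)c(Br)c1OC(=C)c1ccc(O[Si](C)(C)C(C)(C)C)cc1O[Si](C)(C)C(C)(C)C | intermediate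
28 | aryllithium from 27 (lithium in place of bromine) | C=C(C)[C@H](CCC(C)(C)O[Si](CC)(CC)CC)Cc1c(O[Si](C(C)C)(C(C)C)C(C)C)cc(OC)c([Li])c1OC(=C)c1ccc(O[Si](C)(C)C(C)(C)C)cc1O[Si](C)(C)C(C)(C)C | intermediate
29 | 2-({1-[2,4-bis(tert-butyldimethylsilyloxy)phenyl]vinyl}oxy)-6-methoxy-3-[(2R)-5-methyl-2-(prop-1-en-2-yl)-5-(triethylsilyloxy)hexyl]-4-(triisopropylsilyloxy)benzaldehyde | C=C(C)[C@H](CCC(C)(C)O[Si](CC)(CC)CC)Cc1c(O[Si](C(C)C)(C(C)C)C(C)C)cc(OC)c(C=O)c1OC(=C)c1ccc(O[Si](C)(C)C(C)(C)C)cc1O[Si](C)(C)C(C)(C)C | intermediate
30 | (2S)-2-[2,4-bis(tert-butyldimethylsilyloxy)phenyl]-5-methoxy-8-[(2R)-5-methyl-2-(prop-1-en-2-yl)-5-(triethylsilyloxy)hexyl]-7-(triisopropylsilyloxy)-2,3-dihydro-4H-chromen-4-one | C=C(C)[C@H](CCC(C)(C)O[Si](CC)(CC)CC)Cc1c(O[Si](C(C)C)(C(C)C)C(C)C)cc(OC)c2c1O[C@H](c1ccc(O[Si](C)(C)C(C)(C)C)cc1O[Si](C)(C)C(C)(C)C)CC2=O | intermediate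
31 | (2S)-2-(2,4-dihydroxyphenyl)-7-hydroxy-8-[(2R)-5-hydroxy-5-methyl-2-(prop-1-en-2-yl)hexyl]-5-methoxy-2,3-dihydro-4H-chromen-4-one | C=C(C)[C@H](CCC(C)(C)O)Cc1c(O)cc(OC)c2c1O[C@H](c1ccc(O)cc1O)CC2=O | target

## Step count and least certain steps

Total: 18 steps. Longest linear sequence: 15 steps (steps 1–6, 9–12 and 14–18, from 1).

**Step 17 (key step).** The likely failures are decarbonylation of the acyl rhodium hydride before insertion, insertion in the opposite sense leading to five-membered closure with a quaternary carbon, β-aryloxide elimination from the alkylrhodium, and weak facial discrimination. The fallback uses known chemistry and builds C2 by conjugate addition instead. It sets out from 22 and rejoins at 30. Phenol 22 would be deprotonated and subjected to bromine–lithium exchange with t-BuLi, and acylation with N-methoxy-N-methylacetamide would give the acetophenone F1. Condensation with N,N-dimethylformamide dimethyl acetal would give the enaminone F2, which cyclises with loss of dimethylamine (Me3SiCl, DMF) to the chromone F3. Separately, 4-bromoresorcinol would be silylated to the aryl bromide F4 and converted by bromine–lithium exchange and borylation into the boronic acid F5. The established rhodium-catalysed asymmetric 1,4-addition of arylboronic acids to chromones ([Rh(OH)(cod)]2, electron-poor chiral bisphosphine, toluene–water) would then join F5 to F3 and set C2 under ligand control, giving 30.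

**Step 9.** Transmetalation to the doubly ortho-substituted arylpalladium may be slow, so that reduction of the aryl iodide and β-hydride elimination of the alkyl group compete. The fallback changes the organometallic partner to boron (B-alkyl Suzuki–Miyaura coupling). It sets out from 11 and rejoins at 17. Iodide 11 would undergo iodine–lithium exchange with t-BuLi in Et2O at −78 °C to the alkyllithium F6, which is trapped with B-methoxy-9-borabicyclo[3.3.1]nonane as the lithium borinate F7. This is coupled in the same flask with 15 (PdCl2(dppf), aq. K3PO4, DMF) to give 17.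

**Step 11.** The tertiary TES ether may be lost or exchanged, or the second acetal may be cleaved incompletely. The fallback replaces the MOM groups by acetals that fall off under far milder conditions. It sets out from 12 and rejoins at 21. Compound 12 would be converted with dihydropyran and pyridinium p-toluenesulfonate into the bis-THP ether F8 and lithiated and iodinated as in step 8 to the iodide F9. Coupling with 16 as in step 9 would give the arene F10, and lithiation and bromination as in step 10 the bromide F11. Pyridinium p-toluenesulfonate in ethanol at 45 °C would then release 21.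

**Step 12.** Silylation may occur at both hydroxyls or at the more acidic one next to bromine. The fallback differentiates the oxygens before the bromine is present and lets the free hydroxyl direct the halogenation. It sets out from 17 and rejoins at 22. Compound 17 would be deprotected under the conditions of step 11 to the symmetric diol F12, whose two hydroxyls are equivalent. Monosilylation with i-Pr3SiCl would give the phenol F13 (the same compound as A1). Amine-catalysed ortho-bromination (N-bromosuccinimide, cat. i-Pr2NH, CH2Cl2, 0 °C) should place bromine next to the free hydroxyl, since the para position is shielded by the TIPS ether, and give 22.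

**Step 15.** The titanium methylidene may decompose faster than it adds to a carbonyl shielded by bromine and the benzylic CH2 on one side and by an ortho silyloxy group on the other, leaving the ester unchanged. The fallback moves the methylenation to an ester without the ortho bromine and introduces the formyl group by deprotonation. It sets out from 17 and rejoins at 29. Via diol F12 and phenol F13 (see step 12), acylation with 25 would give the ester F14, and Cp2TiMe2 would convert it into the enol ether F15. Lithiation with s-BuLi and TMEDA at −78 °C is expected to occur between the methoxy group and the enol ether oxygen, since the other ring hydrogen is screened by the TIPS group. Formylation with DMF would then give 29, though with less certain site control than in step 16.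

## Further compounds

F1 | step 17 | 1-{2-hydroxy-6-methoxy-3-[(2R)-5-methyl-2-(prop-1-en-2-yl)-5-(triethylsilyloxy)hexyl]-4-(triisopropylsilyloxy)phenyl}ethan-1-one | C=C(C)[C@H](CCC(C)(C)O[Si](CC)(CC)CC)Cc1c(O[Si](C(C)C)(C(C)C)C(C)C)cc(OC)c(C(C)=O)c1O
F2 | step 17 | (E)-3-(dimethylamino)-1-{2-hydroxy-6-methoxy-3-[(2R)-5-methyl-2-(prop-1-en-2-yl)-5-(triethylsilyloxy)hexyl]-4-(triisopropylsilyloxy)phenyl}prop-2-en-1-one | C=C(C)[C@H](CCC(C)(C)O[Si](CC)(CC)CC)Cc1c(O[Si](C(C)C)(C(C)C)C(C)C)cc(OC)c(C(=O)/C=C/N(C)C)c1O
F3 | step 17 | 5-methoxy-8-[(2R)-5-methyl-2-(prop-1-en-2-yl)-5-(triethylsilyloxy)hexyl]-7-(triisopropylsilyloxy)-4H-chromen-4-one | C=C(C)[C@H](CCC(C)(C)O[Si](CC)(CC)CC)Cc1c(O[Si](C(C)C)(C(C)C)C(C)C)cc(OC)c2c1OC=CC2=O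
F4 | step 17 | 1-bromo-2,4-bis(tert-butyldimethylsilyloxy)benzene | CC(C)(C)[Si](C)(C)Oc1ccc(Br)c(O[Si](C)(C)C(C)(C)C)c1
F5 | step 17 | [2,4-bis(tert-butyldimethylsilyloxy)phenyl]boronic acid | OB(O)c1ccc(O[Si](C)(C)C(C)(C)C)cc1O[Si](C)(C)C(C)(C)C
F6 | step 9 | [(2S)-5-methyl-2-(prop-1-en-2-yl)-5-(triethylsilyloxy)hexyl]lithium | C=C(C)[C@H](CCC(C)(C)O[Si](CC)(CC)CC)C[Li]
F7 | step 9 | lithium 9-methoxy-9-[(2S)-5-methyl-2-(prop-1-en-2-yl)-5-(triethylsilyloxy)hexyl]-9-boranuidabicyclo[3.3.1]nonane | C=C(C)[C@H](CCC(C)(C)O[Si](CC)(CC)CC)C[B-]1(OC)C2CCCC1CCC2.[Li+]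
F8 | step 11 | 1-methoxy-3,5-bis(tetrahydropyran-2-yloxy)benzene (mixture of stereoisomers) | COc1cc(OC2CCCCO2)cc(OC2CCCCO2)c1
F9 | step 11 | 2-iodo-5-methoxy-1,3-bis(tetrahydropyran-2-yloxy)benzene (mixture of stereoisomers) | COc1cc(OC2CCCCO2)c(I)c(OC2CCCCO2)c1
F10 | step 11 | triethyl{[(5R)-6-[4-methoxy-2,6-bis(tetrahydropyran-2-yloxy)phenyl]-2-methyl-5-(prop-1-en-2-yl)hexan-2-yl]oxy}silane (mixture at the acetal carbons) | C=C(C)[C@H](CCC(C)(C)O[Si](CC)(CC)CC)Cc1c(OC2CCCCO2)cc(OC)cc1OC1CCCCO1
F11 | step 11 | {[(5R)-6-[3-bromo-4-methoxy-2,6-bis(tetrahydropyran-2-yloxy)phenyl]-2-methyl-5-(prop-1-en-2-yl)hexan-2-yl]oxy}triethylsilane (mixture at the acetal carbons) | C=C(C)[C@H](CCC(C)(C)O[Si](CC)(CC)CC)Cc1c(OC2CCCCO2)c(Br)c(OC)cc1OC1CCCCO1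
F12 | step 12 | 5-methoxy-2-[(2R)-5-methyl-2-(prop-1-en-2-yl)-5-(triethylsilyloxy)hexyl]benzene-1,3-diol | C=C(C)[C@H](CCC(C)(C)O[Si](CC)(CC)CC)Cc1c(O)cc(OC)cc1O
F13 | step 12 | 5-methoxy-2-[(2R)-5-methyl-2-(prop-1-en-2-yl)-5-(triethylsilyloxy)hexyl]-3-(triisopropylsilyloxy)phenol | C=C(C)[C@H](CCC(C)(C)O[Si](CC)(CC)CC)Cc1c(O)cc(OC)cc1O[Si](C(C)C)(C(C)C)C(C)C
F14 | step 15 | 5-methoxy-2-[(2R)-5-methyl-2-(prop-1-en-2-yl)-5-(triethylsilyloxy)hexyl]-3-(triisopropylsilyloxy)phenyl 2,4-bis(tert-butyldimethylsilyloxy)benzoate | C=C(C)[C@H](CCC(C)(C)O[Si](CC)(CC)CC)Cc1c(O[Si](C(C)C)(C(C)C)C(C)C)cc(OC)cc1OC(=O)c1ccc(O[Si](C)(C)C(C)(C)C)cc1O[Si](C)(C)C(C)(C)C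
F15 | step 15 | 5-methoxy-2-[(2R)-5-methyl-2-(prop-1-en-2-yl)-5-(triethylsilyloxy)hexyl]-3-(triisopropylsilyloxy)phenyl 1-[2,4-bis(tert-butyldimethylsilyloxy)phenyl]vinyl ether | C=C(C)[C@H](CCC(C)(C)O[Si](CC)(CC)CC)Cc1c(O[Si](C(C)C)(C(C)C)C(C)C)cc(OC)cc1OC(=C)c1ccc(O[Si](C)(C)C(C)(C)C)cc1O[Si](C)(C)C(C)(C)C
A1 | alternative 1 | 5-methoxy-2-[(2R)-5-methyl-2-(prop-1-en-2-yl)-5-(triethylsilyloxy)hexyl]-3-(triisopropylsilyloxy)phenol | C=C(C)[C@H](CCC(C)(C)O[Si](CC)(CC)CC)Cc1c(O)cc(OC)cc1O[Si](C(C)C)(C(C)C)C(C)C
A2 | alternative 1 | 3-methoxycyclobut-2-en-1-one | COC1=CC(=O)C1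
A3 | alternative 1 | triisopropyl{[(4R)-7-methyl-4-(prop-1-en-2-yl)-7-(triethylsilyloxy)oct-1-yn-1-yl]oxy}silane | C=C(C)[C@H](CCC(C)(C)O[Si](CC)(CC)CC)CC#CO[Si](C(C)C)(C(C)C)C(C)C
A4 | alternative 1 | (R)-limonene | CC1=CC[C@@H](CC1)C(C)=C
A5 | alternative 2 | (2S)-7-(allyloxy)-2-[2,4-bis(allyloxy)phenyl]-5-methoxy-8-[(2R)-5-methyl-2-(prop-1-en-2-yl)-5-(triethylsilyloxy)hexyl]-2,3-dihydro-4H-chromen-4-one | C=C(C)[C@H](CCC(C)(C)O[Si](CC)(CC)CC)Cc1c(OCC=C)cc(OC)c2c1O[C@H](c1ccc(OCC=C)cc1OCC=C)CC2=O
A6 | alternative 2 | (3S)-1-{4-(allyloxy)-2-fluoro-6-methoxy-3-[(2R)-5-methyl-2-(prop-1-en-2-yl)-5-(triethylsilyloxy)hexyl]phenyl}-3-[2,4-bis(allyloxy)phenyl]-3-hydroxypropan-1-one | C=C(C)[C@H](CCC(C)(C)O[Si](CC)(CC)CC)Cc1c(OCC=C)cc(OC)c(C(=O)C[C@H](O)c2ccc(OCC=C)cc2OCC=C)c1F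
A7 | alternative 3 | (2S)-7-acetoxy-2-(2,4-diacetoxyphenyl)-5-methoxy-8-[(2R)-5-methyl-2-(prop-1-en-2-yl)-5-(triethylsilyloxy)hexyl]-2,3-dihydro-4H-chromen-4-one | C=C(C)[C@H](CCC(C)(C)O[Si](CC)(CC)CC)Cc1c(OC(C)=O)cc(OC)c2c1O[C@H](c1ccc(OC(C)=O)cc1OC(C)=O)CC2=O
A8 | alternative 3 | (3S)-3-{3-acetoxy-5-methoxy-2-[(2R)-5-methyl-2-(prop-1-en-2-yl)-5-(triethylsilyloxy)hexyl]phenoxy}-3-(2,4-diacetoxyphenyl)propanoic acid | C=C(C)[C@H](CCC(C)(C)O[Si](CC)(CC)CC)Cc1c(OC(C)=O)cc(OC)cc1O[C@H](c1ccc(OC(C)=O)cc1OC(C)=O)CC(=O)O
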